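The route rests on one disconnection in ring A (terpenoid numbering: ring A = C1–C5, C10; ring B = C5–C10; ring C = C8, C9, C11–C14): the C4–C5 bond is traced back to a C4–C10 bond of a 1,2,2-trimethylcyclopentane. The key step exploits the C6 oxygen next to C5–H, which lies between the quaternary carbons C4 and C10. MeAlCl2 opens a C5–C6 epoxide, C4 migrates from C10 to C5, and the resulting C10 cation closes rings B and C onto an E-alkene and a silyl enol ether. One operation gives three rings and sets C5, C8, C9 and C10. The precursor is an open-chain epoxy diene bearing a cyclopentane.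

Key step: step 13

Numbering used below: ring D is the oxolane (O, C13, C5', C4', C3'). Ring E is the cyclohexanone C1'(=O), C2'(CH3), C3'(O), C4'(OH), C5'(bonded to C13), C6'. CIP descriptors refer to this numbering.

Remark on the chemistry: the cyclopentane carbon that becomes C10 is carried as both configurations (compounds 2–10 and 20). The SMILES leave it open, because step 13 makes this carbon planar.

Step 1
Reactants: 1 2,2-dimethylcyclopentan-1-one
Product: 2 2,2-dimethylcyclopentane-1-carbonitrile
Conditions: TosMIC, t-BuOK, DME/EtOH, 0 to 40 °C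
Reagents that add atoms: TosMIC Cc1ccc(cc1)S(=O)(=O)C[N+]#[C-]
Why: The Van Leusen reductive cyanation converts the hindered ketone directly into the one-carbon-longer nitrile, and the new stereocentre is racemic and removed in step 2.

Step 2
Reactants: 2 2,2-dimethylcyclopentane-1-carbonitrile
Product: 4 1,2,2-trimethylcyclopentane-1-carbonitrile, via lithiated nitrile 3 (not isolated)
Conditions: LDA, THF, −78 °C; MeI, −78 °C to rt
Reagents that add atoms: iodomethane CI
Why: Alkylation of the small, linear nitrile anion with MeI builds the quaternary carbon next to the gem-dimethyl carbon, racemic by design because this carbon (later C10) becomes planar in step 13.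

Step 3
Reactants: 4 1,2,2-trimethylcyclopentane-1-carbonitrile
Product: 6 1,2,2-trimethylcyclopentane-1-carbaldehyde, via N-aluminated imine 5 (not isolated)
Conditions: i-Bu2AlH, toluene, −78 to 0 °C; 1 M HCl
Reagents that add atoms: water O
Why: Partial reduction of a nitrile with i-Bu2AlH stops at the N-aluminated imine, which acid hydrolysis turns into the non-enolisable aldehyde (C5).

Step 4
Reactants: 6 1,2,2-trimethylcyclopentane-1-carbaldehyde
Product: 7 ethyl (2E)-3-(1,2,2-trimethylcyclopentyl)prop-2-enoate
Conditions: (EtO)2P(O)CH2CO2Et, NaH, THF, 0 °C to rt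
Reagents that add atoms: triethyl phosphonoacetate CCOC(=O)CP(=O)(OCC)OCC
Why: The Horner–Wadsworth–Emmons olefination of a pivaldehyde-like aldehyde with a stabilised phosphonate is reliably E-selective and adds C6 and C7.

Step 5
Reactants: 7 ethyl (2E)-3-(1,2,2-trimethylcyclopentyl)prop-2-enoate
Product: 8 (2E)-3-(1,2,2-trimethylcyclopentyl)prop-2-en-1-ol
Conditions: i-Bu2AlH (2.2 equiv), CH2Cl2, −78 °C; aq. Rochelle salt
Reagents that add atoms: none
Why: 1,2-Reduction of the enoate with i-Bu2AlH gives the E-allylic alcohol that the directed epoxidation needs.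

Step 6
Reactants: 8 (2E)-3-(1,2,2-trimethylcyclopentyl)prop-2-en-1-ol
Product: 9 [(2S,3S)-3-(1,2,2-trimethylcyclopentyl)oxiran-2-yl]methanol
Conditions: Ti(OiPr)4 (10 mol %), L-(+)-diethyl tartrate (12 mol %), t-BuOOH, 4 Å MS, CH2Cl2, −20 °C
Reagents that add atoms: tert-butyl hydroperoxide CC(C)(C)OO
Why: In the Sharpless asymmetric epoxidation the titanium–L-(+)-tartrate catalyst delivers oxygen to one face of the E-allylic alcohol under reagent control, which sets C5 (S) and C6 (S) as a trans epoxide in both C10 epimers.

Step 7
Reactants: 9 [(2S,3S)-3-(1,2,2-trimethylcyclopentyl)oxiran-2-yl]methanol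
Product: 10 [(2S,3S)-3-(1,2,2-trimethylcyclopentyl)oxiran-2-yl]methyl trifluoromethanesulfonate
Conditions: Tf2O, 2,6-lutidine, CH2Cl2, −78 °C, used crude
Reagents that add atoms: triflic anhydride O=S(=O)(OS(=O)(=O)C(F)(F)F)C(F)(F)F
Why: O-Sulfonylation of the primary alcohol at low temperature with a hindered base leaves the epoxide untouched and makes C7 a strong electrophile.

Step 8
Reactants: 11 2-(2-bromoethyl)-2-methyl-1,3-dioxolane, 12 prop-1-yn-1-yllithium
Product: 13 2-methyl-2-(pent-3-yn-1-yl)-1,3-dioxolane
Conditions: THF/DMPU, −78 °C to rt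
Reagents that add atoms: none
Why: SN2 alkylation of a lithium acetylide with a primary bromide in a dipolar cosolvent joins C9 to C11.

Step 9
Reactants: 13 2-methyl-2-(pent-3-yn-1-yl)-1,3-dioxolane
Product: 15 2-[(3E)-4-iodopent-3-en-1-yl]-2-methyl-1,3-dioxolane, via alkenylzirconocene chloride 14 (not isolated)
Conditions: Cp2Zr(H)Cl (1.5 equiv), THF, 40 °C; I2, 0 °C
Reagents that add atoms: iodine II
Why: Syn-hydrozirconation with excess Schwartz reagent equilibrates zirconium to the less hindered, methyl-bearing alkyne carbon, and iodinolysis with retention gives the E-iodide (later C8=C9).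

Step 10
Reactants: 15 2-[(3E)-4-iodopent-3-en-1-yl]-2-methyl-1,3-dioxolane
Product: 16 (5E)-6-iodohept-5-en-2-one
Conditions: 1 M HCl, THF, rt
Reagents that add atoms: water O
Why: The acid-catalysed ketal hydrolysis is done before the epoxide enters the molecule, and the alkenyl iodide is inert to it.

Step 11
Reactants: 16 (5E)-6-iodohept-5-en-2-one
Product: 18 tert-butyl{[(5E)-6-iodohepta-1,5-dien-2-yl]oxy}dimethylsilane, via lithium enolate 17 (not isolated)
Conditions: LDA, THF, −78 °C; TBSCl, DMPU, −78 to 0 °C
Reagents that add atoms: TBSCl CC(C)(C)[Si](C)(C)Cl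
Why: Kinetic deprotonation of the methyl ketone at CH3 followed by O-silylation gives the terminal silyl enol ether (C13=C14), and the iodide has no anti hydrogen for elimination.

Step 12
Reactants: 18 tert-butyl{[(5E)-6-iodohepta-1,5-dien-2-yl]oxy}dimethylsilane, 10 [(2S,3S)-3-(1,2,2-trimethylcyclopentyl)oxiran-2-yl]methyl trifluoromethanesulfonate
Product: 20 tert-butyl(dimethyl)({(5E)-6-methyl-7-[(2S,3S)-3-(1,2,2-trimethylcyclopentyl)oxiran-2-yl]hepta-1,5-dien-2-yl}oxy)silane, via alkenylmagnesium chloride 19 (not isolated)
Conditions: i-PrMgCl·LiCl, THF, 0 °C to rt; CuI (10 mol %); 10, −78 to −20 °C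
Reagents that add atoms: none
Why: Iodine–magnesium exchange with retention of alkene geometry is followed by CuI-catalysed sp2–sp3 cross-coupling of the Grignard reagent with the primary triflate, which is much faster than attack on the hindered epoxide and forms the C7–C8 bond.

Step 13
Reactants: 20 tert-butyl(dimethyl)({(5E)-6-methyl-7-[(2S,3S)-3-(1,2,2-trimethylcyclopentyl)oxiran-2-yl]hepta-1,5-dien-2-yl}oxy)silane
Product: 22 tricyclic hydroxy ketone (5R,6S,8R,9R,10S), via ring-enlarged C10 cation 21 (not isolated)
Conditions: MeAlCl2 (1.5 equiv), CH2Cl2 (high dilution), −78 °C; aq. NaHCO3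
Reagents that add atoms: none
Why: Proposed new method: MeAlCl2 binds the epoxide oxygen, the C5–O bond breaks while the anti-periplanar C10–C4 ring bond shifts to C5 (Wagner–Meerwein shift, inversion at C5, C6–O untouched), so the cyclopentane C10/C1/C2/C3/C4 takes up C5 and becomes ring A with a tertiary cation at C10 (21). The closest known reaction types are the semipinacol ring enlargement of 1-(oxiranyl)cycloalkanols, the BF3-induced alkyl shift of tert-alkyl oxiranes and the epoxide-initiated polyene cyclisation that ends on a silyl enol ether; new is that the shifted cation, not the epoxide carbon, starts the cyclisation. Ring A is formed by one-carbon enlargement, ring B closes 6-endo-trig (C9 of the E-alkene on C10) and ring C closes 6-endo-trig (enol ether carbon C14 on the C8 cation), after which loss of the silyl group leaves the C13 ketone. C5 is controlled by the stereospecific anti migration on the (2S,3S)-epoxide, C10 by attack of C9 anti to the migrated C4 with the side chain equatorial on ring A (trans A/B), and C9 and C8 by anti addition across the E-alkene in a chair–chair fold, which places both angular methyl groups syn to the axial C6–O bond. The step needs migration of C4 in preference to C1, CH3 or the C6 hydride, and this is secured because C4 is the most substituted migrating carbon, a ring-bond shift releases cyclopentane strain, the product cation is tertiary, and neopentyl C5 is closed to direct attack by the alkene. Both C10 epimers of 20 should converge on the same planar cation, so the racemic quaternary carbon costs nothing.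

Step 14
Reactants: 22 tricyclic hydroxy ketone (5R,6S,8R,9R,10S)
Product: 23 tricyclic keto acetate (5R,6S,8R,9R,10S)
Conditions: Ac2O, DMAP (cat.), pyridine, 50 °C
Reagents that add atoms: acetic anhydride CC(=O)OC(C)=O
Why: DMAP-catalysed acylation with gentle heating should overcome the hindrance of the only hydroxyl group (axial C6–OH), and it installs the acetate before any other hydroxyl group exists.

Step 15
Reactants: 24 4-methoxy-3-methylphenol
Product: 25 4,4-dimethoxy-3-methylcyclohexa-2,5-dien-1-one
Conditions: PhI(OAc)2, MeOH, 0 °C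
Reagents that add atoms: methanol CO
Why: Oxidative dearomatisation of a 4-methoxyphenol with PhI(OAc)2 in methanol gives the quinone monoketal that carries all seven carbons of ring E.

Step 16
Reactants: 25 4,4-dimethoxy-3-methylcyclohexa-2,5-dien-1-one
Product: 26 4,4-dimethoxy-3-methylcyclohex-2-en-1-one
Conditions: H2 (1 atm), RhCl(PPh3)3 (5 mol %), toluene/EtOH, rt
Reagents that add atoms: none
Why: Homogeneous hydrogenation with Wilkinson's catalyst selects the disubstituted over the methyl-substituted enone double bond and does not cleave the ketal.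

Step 17
Reactants: 26 4,4-dimethoxy-3-methylcyclohex-2-en-1-one, 23 tricyclic keto acetate (5R,6S,8R,9R,10S)
Product: 28 aldol adduct (13S,5'S), via lithium dienolate 27 (not isolated)
Conditions: LDA, THF, −78 °C; 23, −78 °C; AcOH quench at −78 °C
Reagents that add atoms: none
Why: In this lithium-chelated aldol addition (Zimmerman–Traxler model) of the kinetic cross-conjugated enolate, the axial C8 methyl group blocks the axial path so that C5' enters equatorially (C13–O axial), and the crowded sector between that oxygen and C14 accepts only the enolate C–H, which sets C5'.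

Step 18
Reactants: 28 aldol adduct (13S,5'S)
Product: 30 bridged diketone (13S,2'R,3'S,5'S), via ene-dione 29 (not isolated)
Conditions: 10% aq. oxalic acid on SiO2, CH2Cl2, rt
Reagents that add atoms: water O
Why: Mild ketal hydrolysis unmasks the C1' ketone, and the tertiary C13–OH then adds to C3' in a 5-exo-trig intramolecular oxa-Michael reaction whose tether forces the C3'–O bond cis to C5'–C13, while the enolisable C2' settles with its methyl group equatorial.

Step 19
Reactants: 30 bridged diketone (13S,2'R,3'S,5'S)
Product: 31 target CNP0188572.2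
Conditions: NaBH4 (0.3 equiv), MeOH/CH2Cl2, −78 °C
Reagents that add atoms: none
Why: In this chemo- and diastereoselective hydride reduction the strained, non-enolisable, alkoxy-substituted bridge ketone C4' reacts faster than the C1' ketone, whose axial face lies under the O–C13 bridge. Hydride arrives from the side of the three-carbon bridge because the exo C14H2 group shields the other face, which places the C4'–OH syn to the oxa bridge (4'R).

Compound list
1 | 2,2-dimethylcyclopentan-1-one | CC1(C)CCCC1=O | starting material
2 | 2,2-dimethylcyclopentane-1-carbonitrile (racemic) | CC1(C)CCCC1C#N | intermediate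
3 | lithiated nitrile (N-lithio ketenimine of 2) | CC1(C)CCCC1=C=N[Li] | intermediate
4 | 1,2,2-trimethylcyclopentane-1-carbonitrile (racemic) | CC1(C)CCCC1(C)C#N | intermediate
5 | N-(diisobutylalumanyl)imine of aldehyde 6 | CC1(C)CCCC1(C)C=N[Al](CC(C)C)CC(C)C | intermediate
6 | 1,2,2-trimethylcyclopentane-1-carbaldehyde (racemic) | CC1(C)CCCC1(C)C=O | intermediate
7 | ethyl (2E)-3-(1,2,2-trimethylcyclopentyl)prop-2-enoate (racemic) | CCOC(=O)/C=C/C1(C)CCCC1(C)C | intermediate
8 | (2E)-3-(1,2,2-trimethylcyclopentyl)prop-2-en-1-ol (racemic) | OC/C=C/C1(C)CCCC1(C)C | intermediate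
9 | [(2S,3S)-3-(1,2,2-trimethylcyclopentyl)oxiran-2-yl]methanol (both epimers at the ring quaternary carbon) | OC[C@@H]1O[C@H]1C1(C)CCCC1(C)C | intermediate
10 | [(2S,3S)-3-(1,2,2-trimethylcyclopentyl)oxiran-2-yl]methyl trifluoromethanesulfonate | O=S(=O)(OC[C@@H]1O[C@H]1C1(C)CCCC1(C)C)C(F)(F)F | intermediate
11 | 2-(2-bromoethyl)-2-methyl-1,3-dioxolane | CC1(CCBr)OCCO1 | starting material
12 | prop-1-yn-1-yllithium | CC#C[Li] | starting material
13 | 2-methyl-2-(pent-3-yn-1-yl)-1,3-dioxolane | CC#CCCC1(C)OCCO1 | intermediate
14 | (E)-alkenylzirconocene chloride from 13 (Zr on the methyl-bearing carbon) | Cl[Zr](C1C=CC=C1)(C1C=CC=C1)/C(C)=C/CCC1(C)OCCO1 | intermediate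
15 | 2-[(3E)-4-iodopent-3-en-1-yl]-2-methyl-1,3-dioxolane | I/C(C)=C/CCC1(C)OCCO1 | intermediate
16 | (5E)-6-iodohept-5-en-2-one | I/C(C)=C/CCC(C)=O | intermediate
17 | lithium (5E)-6-iodohepta-1,5-dien-2-olate | I/C(C)=C/CCC(=C)O[Li] | intermediate
18 | tert-butyl{[(5E)-6-iodohepta-1,5-dien-2-yl]oxy}dimethylsilane | I/C(C)=C/CCC(=C)O[Si](C)(C)C(C)(C)C | intermediate
19 | (E)-alkenylmagnesium chloride from 18 | Cl[Mg]/C(C)=C/CCC(=C)O[Si](C)(C)C(C)(C)C | intermediate
20 | tert-butyl(dimethyl)({(5E)-6-methyl-7-[(2S,3S)-3-(1,2,2-trimethylcyclopentyl)oxiran-2-yl]hepta-1,5-dien-2-yl}oxy)silane | CC1(C)CCCC1(C)[C@@H]1O[C@H]1C/C(C)=C/CCC(=C)O[Si](C)(C)C(C)(C)C | intermediate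
21 | ring-enlarged C10 cation (1,3,3-trimethylcyclohexyl cation with the C6 aluminate side chain on C5, zwitterion) | C[C+]1CCCC(C)(C)[C@H]1[C@@H](O[Al-](C)(Cl)Cl)C/C(C)=C/CCC(=C)O[Si](C)(C)C(C)(C)C | intermediate
22 | tricyclic hydroxy ketone (5R,6S,8R,9R,10S): trans-anti-trans rings A–C, C13 ketone, axial C6–OH syn to the C8 and C10 methyl groups | O[C@H]1C[C@]2(C)CC(=O)CC[C@H]2[C@]2(C)CCCC(C)(C)[C@@H]12 | intermediate
23 | tricyclic keto acetate (5R,6S,8R,9R,10S): C6 acetate of 22 | CC(=O)O[C@H]1C[C@]2(C)CC(=O)CC[C@H]2[C@]2(C)CCCC(C)(C)[C@@H]12 | intermediate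
24 | 4-methoxy-3-methylphenol | COc1ccc(O)cc1C | starting material
25 | 4,4-dimethoxy-3-methylcyclohexa-2,5-dien-1-one | COC1(OC)C=CC(=O)C=C1C | intermediate
26 | 4,4-dimethoxy-3-methylcyclohex-2-en-1-one | COC1(OC)CCC(=O)C=C1C | intermediate
27 | lithium cross-conjugated dienolate of 26 | COC1(OC)CC=C(O[Li])C=C1C | intermediate
28 | aldol adduct (13S,5'S): axial C13–OH, equatorial C13–C5' bond to the 4,4-dimethoxy-3-methylcyclohex-2-enone ring | CC(=O)O[C@H]1C[C@]2(C)C[C@@](O)(CC[C@H]2[C@]2(C)CCCC(C)(C)[C@@H]12)[C@@H]1CC(OC)(OC)C(C)=CC1=O | intermediate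
29 | ene-dione (13S,5'S): C1' and C4' ketones, C2'=C3' double bond, free C13–OH | CC(=O)O[C@H]1C[C@]2(C)C[C@@](O)(CC[C@H]2[C@]2(C)CCCC(C)(C)[C@@H]12)[C@@H]1CC(=O)C(C)=CC1=O | intermediate
30 | bridged diketone (13S,2'R,3'S,5'S): 6-oxabicyclo[3.2.1]octane with C4' bridge ketone and C1' ketone, spiro at C13 | CC(=O)O[C@H]1C[C@]2(C)C[C@]3(CC[C@H]2[C@]2(C)CCCC(C)(C)[C@@H]12)O[C@@H]1C(=O)[C@H]3CC(=O)[C@@H]1C | intermediate
31 | CNP0188572.2 (5R,6S,8R,9R,10S,13S,2'R,3'S,4'R,5'R) | CC(=O)O[C@H]1C[C@]2(C)C[C@]3(CC[C@H]2[C@]2(C)CCCC(C)(C)[C@@H]12)O[C@@H]1[C@H](O)[C@H]3CC(=O)[C@@H]1C | target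

Total step count: 19
Longest linear sequence: 13 steps (steps 1–7, 12–14, 17–19)

Steps most likely to fail

1. Step 13.
- **What may go wrong:** Hydride migration from C6 (Meinwald pathway) or proton loss from the C10 cation may outrun the alkyl shift and the two ring closures. The C10 epimer that is born with an axial side chain on ring A may leak into cis ring fusion before ring inversion. Crowding of the axial C6–O–Al group may also slow the chair closure of ring B.
- **Fallback (known chemistry, sets out from 1 and 19, comes back at 22):** The methyl group at C10 is replaced by a hydroxyl group, so that the ring enlargement becomes a semipinacol rearrangement and the cyclisation becomes a separate step. Ketone 1 is treated with dilithiated propargyl alcohol to give alkynediol F1, and NaAlH2(OCH2CH2OMe)2 reduces the alkyne to (E)-enediol F2. Sharpless epoxidation with L-(+)-diethyl tartrate gives epoxy diol F3. Tf2O/2,6-lutidine at −78 °C sulfonylates only the primary hydroxyl group to give hydroxy epoxy triflate F4. CuI-catalysed coupling with 19 (one extra equivalent for the tertiary OH) gives tertiary hydroxy epoxide F5. ZnBr2 in CH2Cl2 then triggers the semipinacol rearrangement: the C10–C4 ring bond migrates anti to the breaking C5–O bond and C10 becomes a ketone, which gives ring-enlarged hydroxy ketone F6. MeLi/CeCl3 at −78 °C adds to the C10 ketone to give tertiary carbinol F7 (either epimer). SnCl4 in CH2Cl2 at −78 °C ionises this carbinol to the C10 cation, which closes rings B and C as in step 13 and gives 22.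

2. Step 18.
- **What may go wrong:** Ring E stands at the hydroquinone oxidation level while the ketal is cleaved. Tautomerisation to an arene, loss of methanol to a methoxyphenol, or retro-aldol cleavage may therefore compete with the oxa-Michael closure.
- **Fallback (sets out from 28, comes back at 30):** The oxidation level of ring E is lowered before the ketal is opened. Luche reduction (NaBH4, CeCl3, MeOH, −78 °C) of the C4' ketone gives allylic alcohol ketal F8 (either C4' epimer is acceptable). Oxalic acid on SiO2 then gives hydroxy enone F9, which cannot aromatise by tautomerisation. A catalytic amount of DBU closes it by oxa-Michael addition to bridged hydroxy ketone F10. Dess–Martin periodinane oxidises the C4' alcohol of both epimers to 30, from which step 19 sets C4'.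

3. Step 17.
- **What may go wrong:** Proton transfer from ketone 23 to the basic enolate, retro-aldol reaction of the lithium aldolate on warming, and weak discrimination between the two enolate faces.
- **Fallback (sets out from 27, comes back at 28):** The enolate is generated reductively on an oxophilic, non-basic metal. Enolate 27 is quenched with N-bromosuccinimide to give bromo enone F11. F11 and 23 are added together to SmI2 in THF at −78 °C (samarium Reformatsky reaction). The samarium enolate F12 adds to C13 through the same closed transition state, and the aldolate of trivalent samarium does not revert. Aqueous work-up gives 28.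

Further compounds
F1 | step 13 | alkynediol, 1-(3-hydroxyprop-1-yn-1-yl)-2,2-dimethylcyclopentan-1-ol | CC1(C)CCCC1(O)C#CCO
F2 | step 13 | (E)-enediol, 1-[(1E)-3-hydroxyprop-1-en-1-yl]-2,2-dimethylcyclopentan-1-ol | CC1(C)CCCC1(O)/C=C/CO
F3 | step 13 | epoxy diol, 1-[(2R,3S)-3-(hydroxymethyl)oxiran-2-yl]-2,2-dimethylcyclopentan-1-ol | OC[C@@H]1O[C@H]1C1(O)CCCC1(C)C
F4 | step 13 | hydroxy epoxy triflate, primary triflate of F3 | O=S(=O)(OC[C@@H]1O[C@H]1C1(O)CCCC1(C)C)C(F)(F)F
F5 | step 13 | tertiary hydroxy epoxide, analogue of 20 with OH in place of the C10 methyl group | CC1(C)CCCC1(O)[C@@H]1O[C@H]1C/C(C)=C/CCC(=C)O[Si](C)(C)C(C)(C)C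
F6 | step 13 | ring-enlarged hydroxy ketone, 3,3-dimethylcyclohexanone bearing the C6 carbinol side chain on C5 | O=C1CCCC(C)(C)[C@H]1[C@@H](O)C/C(C)=C/CCC(=C)O[Si](C)(C)C(C)(C)C
F7 | step 13 | tertiary carbinol, methyl adduct of F6 at C10 (C10 open) | CC1(O)CCCC(C)(C)[C@H]1[C@@H](O)C/C(C)=C/CCC(=C)O[Si](C)(C)C(C)(C)C
F8 | step 18 | allylic alcohol ketal, C4' alcohol of 28 (C4' open) | CC(=O)O[C@H]1C[C@]2(C)C[C@@](O)(CC[C@H]2[C@]2(C)CCCC(C)(C)[C@@H]12)[C@@H]1CC(OC)(OC)C(C)=CC1O
F9 | step 18 | hydroxy enone, C1' enone with C4'–OH and C13–OH (C4' open) | CC(=O)O[C@H]1C[C@]2(C)C[C@@](O)(CC[C@H]2[C@]2(C)CCCC(C)(C)[C@@H]12)[C@@H]1CC(=O)C(C)=CC1O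
F10 | step 18 | bridged hydroxy ketone, oxa-Michael product of F9 (C4' open) | CC(=O)O[C@H]1C[C@]2(C)C[C@]3(CC[C@H]2[C@]2(C)CCCC(C)(C)[C@@H]12)O[C@@H]1C(O)[C@H]3CC(=O)[C@@H]1C
F11 | step 17 | bromo enone, 6-bromo-4,4-dimethoxy-3-methylcyclohex-2-en-1-one | COC1(OC)CC(Br)C(=O)C=C1C
F12 | step 17 | samarium enolate of 26 | COC1(OC)CC=C(O[Sm](I)I)C=C1C
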